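As the chemist on this coupling I had two earlier runs and a more concentrated flask to call.

| setting | Wednesday's | Thursday's | flask |
|---|---|---|---|
| starting material | 5 mM | 7.5 mM | 10 mM |
| coupling partner | 1.8 equiv | 1.8 equiv | 1.80 equiv |
| remark | run made earlier | run made earlier |  |
| time |  |  | 5.0 min |

| run | time / min | starting material / % | single product / % | other mono adduct / % |
|---|---|---|---|---|
| Wednesday's | 0.833 | 83 | 12 | 8 |
| Wednesday's | 1.50 | 75 | 21 | 13 |
| Wednesday's | 2.50 | 62 | 29 | 12 |
| Wednesday's | 3.00 | 52 | 26 | 16 |
| Wednesday's | 4.00 | 45 | 30 | 16 |
| Thursday's | 0.833 | 72 | 16 | 10 |
| Thursday's | 1.50 | 63 | 23 | 14 |
| Thursday's | 2.50 | 46 | 35 | 15 |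
| Thursday's | 3.00 | 43 | 39 | 18 |
| Thursday's | 4.00 | 35 | 42 | 17 |

(scatter of a reading: 2 percentage points)

- starting material at 5.0 min, in percent of the starting material charged
- single product at 5.0 min, in percent of the starting material charged
- other mono adduct at 5.0 min, in percent of the starting material charged
- double product at 5.0 min, in percent of the starting material charged

- a reading or a percentage of single product counts all its forms, free or not

Pooling the readings of both runs at 4.00 min gave 0.275, and I carried this as the mono share, the fraction of other mono adduct standing per fraction of starting material converted, a net selectivity. On Thursday's run the same ratio read lower at the last reading, 0.262, than at the first, 0.357, which is why I pooled late readings.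

The forecast gave 23% starting material, 48% single product, 17% other mono adduct and 12% double product, saying of the adduct “then levels off near 16–18%, so it is probably being consumed about as fast as it forms”. My mono share, put on the forecast's conversion, gave 21.2% other mono adduct, above its figure.

The flask gave 19.0% starting material, 49.4% single product, 22.9% other mono adduct and 8.20% double product, so the forecast's other mono adduct stood 5.9 percentage points low.

    crystals ⇌ single product, rate k1*(cs1 - [single product]) while solid is left; crystals form when [single product] > cs1 (solubility = 0.300 mM, k = 0.108 /s)
    starting material + single product → side product (k = 0.0429 /M/s)
    coupling partner + other mono adduct → double product + released group (k = 0.0795 /M/s)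
    starting material + coupling partner → single product + released group (k = 0.303 /M/s)
    starting material + coupling partner → other mono adduct + released group (k = 0.155 /M/s)
    coupling partner + single product → double product + released group (k = 0.229 /M/s)

At 5.00 min the flask's other mono adduct was still being made 1.62 times as fast as it was used up. The mono share on the flask's actual conversion gives 22.3%, beside the 22.9% found. The same flask with 0.720 equiv of coupling partner kept 55.2% starting material at the same time, so the mono share gives 12.3%, and that flask held 14.2%.

The numbers in the tables are calculated with made-up constants, and the scatter is random.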